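The runs were generated by integration for an exercise; scatter was added.

The gamma run, charged at 0.13 M, and the alpha run, charged at 0.30 M, are best read through x, the fraction of starting material left, and not through the target made.

common to all: gas phase 19 mM (held)
- gamma: starting material 0.13 M; run made earlier
- alpha: starting material 0.30 M; run made earlier
- flask: starting material 0.20 M; time 8.0 h

| run | time / h | target / % |
|---|---|---|
| gamma | 1.33 | 18 |
| gamma | 2.50 | 24 |
| gamma | 4.00 | 26 |
| gamma | 5.00 | 25 |
| gamma | 6.00 | 26 |
| gamma | 8.00 | 16 |
| alpha | 0.667 | 6 |
| alpha | 1.00 | 14 |
| alpha | 2.00 | 19 |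
| alpha | 3.00 | 21 |
| alpha | 5.00 | 29 |
| alpha | 8.00 | 20 |

(each reading ± 1.5 percentage points)

- how much target there is at 8.0 h, in percent of the starting material charged
- concentration of dissolved gas in solution at 8.0 h, in percent of saturation

At the first instant no gas is dissolved, so the gas phase has to feed the solution before starting material can react. Early on, with dissolved gas taken as steady, x decays pseudo-first-order with constant κ, and I read the loss of starting material from the target present:

κ = −ln(1 − y)/t: gamma 0.149 h⁻¹, alpha 0.151 h⁻¹, mean 0.150 h⁻¹

Each κ rests on one reading with its scatter, and it counts target still present, not what has gone on to over-reacted product.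

In the middle, formation and over-reaction each take dissolved gas at first order, so the gas level cancels when you follow target y against x. Target peaks where making equals using, at x = s·y. The alpha run has its highest reading at 5.00 h, and I take that reading as its peak:

x = exp(−κt) = 47.0 %, y = 29 %, s = x/y = 1.62

This s, a reading from one peak, is my selectivity factor, the rate constant of over-reaction over that of formation.

Towards the end, x falls below its peak value and target declines. My reckoning for the flask at 8.0 h:

x = 30.1 %, y = (x^s − x)/(1 − s) = 25.5 %

Since κ counts target still present, I hold this x, and with it this y, as a high value. The forecast differs, giving 18 % (14 % to 22 %) and 60 % of saturation (35 % to 85 %): “Interpolating at 8 h between 16% (0.13 M) and 20% (0.30 M) gives about 18% at 0.20 M”.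

    dissolved gas + target → over-reacted product (k = 31.0 L mol⁻¹ h⁻¹)
    dissolved gas → decomposed reagent (k = 0.230 h⁻¹)
    starting material + dissolved gas → target (k = 17.0 L mol⁻¹ h⁻¹)
    2 dissolved gas → homo dimer (k = 15.0 L mol⁻¹ h⁻¹)
    gas phase ⇌ dissolved gas, rate k5*(csat - [dissolved gas]) (kL = 4.90 h⁻¹)

The flask gives 19.8 % target and dissolved gas at 64.8 % of saturation, each within the forecast's range. At 8.0 h the flask holds 23 % of its starting material, less than my 30.1 %, and that x with s = 1.62 gives 22.2 % target.

A neighbouring flask, the same charge read at 2.0 h, has 72 % left, so the rule gives 21.4 %. Its computed target is 20.8 %.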